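| setting | spring | flask |
|---|---|---|
| substrate | 0.028 M | 0.028 M |
| precatalyst | 5.2 × 10⁻⁴ mol% | 5.2 × 10⁻⁴ mol% |
| remark | the very flask that is asked about, followed so far |  |
| time |  | 12 min |

spring run (percent of the substrate charged)

| time / min | substrate / % | product / % |
|---|---|---|
| 0.833 | 78.6 | 21.3 |
| 2.00 | 19.1 | 81.1 |
| 2.50 | 5.8 | 94.1 |
| 4.00 | 3.6 | 96.9 |

(standard deviation of a reading: 0.5 percentage points)



- part of the substrate gone at 12 min
- the product standing at 12 min, as a percentage of the substrate charged

Substrate in this flask fell by 13 percentage points between 2.00 min and 2.50 min, but by less, 2.2 points, over the longer stretch to 4.00 min, so the reaction is stalling well before 12 min. At that last reading substrate and product add up to 100.5% of the charge, and the catalyst was charged at just 5.2 × 10⁻⁴ mol%. A stop can be described by two amounts, standing substrate and standing product. Product over substrate at the stop is the stopping ratio Q, a reaction quotient, read here as 26.9, with the scatter of a small reading in it. If Q holds, substrate left is 3.58%, so this reckoning gives 96.4% for both answers.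

The forecast, holding that “little further change is expected”, is higher: 97.5% gone (96.3% to 99.6%) and 97.5% product (96% to 99.5%).

The flask gives 96.7% gone and 96.7% product.

    substrate + enzyme ⇌ complex (K = 820 M⁻¹, k = 1.40 × 10⁶ M⁻¹ s⁻¹)
    complex ⇌ enzyme + product (K = 0.0360 M, k = 4700 s⁻¹)
    precatalyst → enzyme (k = 0.00980 s⁻¹)

The substrate and product of this flask have come to rest, with a change of 0 points over the second half of the time. Its substrate stands at 3.3%, which is 0.28 points below the share reckoned from Q. The neighbour with 0.017 M of substrate also stands at 3.3%. Ten times the time moves this flask's substrate by 0 points. Precatalyst still falls, from 0.0862% of the catalyst charged at 12.0 min to 0% at 120 min.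

The readings come from a simulation for substances that don't exist, noise included.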